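**Retrosynthetic overview**

- Numbering follows farnesane: chain C1–C12 (C1 is the CH2Br carbon), C13 on C11, C14 on C7, C15 on C3. The target is then (2R,4R,6S,7S,10S): a bromocyclohexane (C6–C11) trans-fused along C6–C7 to an oxepane (O, C2–C7).
- Enabling feature: the C10–Br, C6–C11 and O–C7 bonds stand exactly as the outcome of a bromonium-initiated anti addition across an (E)-C6=C7 alkene, and the ether oxygen sits on C2, which a (3Z)-alkene can hold cis to C5 and within reach of C7.
- Disconnections: (a) C4–OH and the C3=C15 methylidene ⇒ C3=C4 alkene via its α-epoxide; (b) key cascade: C10–Br, C6–C11 (cyclohexane, first ring) and O–C7 (oxepane, second ring) ⇒ acyclic (2R,3Z,6E)-bromohydrin triene; (c) C3=C4 ⇒ (Z)-selective Wittig reaction of a glycerate-derived methyl ketone (C1–C3, C15; source of C2) with a homogeranyl ylide (C4–C14) from geranyl bromide.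

Key step: step 7

Remark: the thiophosphoramide antipode that brominates the Si face of C10 cannot be predicted with certainty for this substrate and is fixed in a pilot run; both antipodes derive from (R)- or (S)-BINOL.

**Route**

Step 1
Reactants: 1 methyl (S)-2,2-dimethyl-1,3-dioxolane-4-carboxylate
Product: 3 (S)-1-(2,2-dimethyl-1,3-dioxolan-4-yl)ethan-1-one, via Weinreb amide 2 (not isolated)
Conditions: MeNHOMe·HCl, i-PrMgCl, THF, −20 °C; then MeMgCl, −20 → 0 °C; aq. NH4Cl
Reagents that add atoms: MeMgCl, C[Mg]Cl; N,O-dimethylhydroxylamine hydrochloride, CNOC.Cl (its atoms stay only in 2)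
Why: Weinreb ketone synthesis in one flask: the magnesium amide converts the ester into the N-methoxy-N-methylamide, whose chelated adduct with MeMgCl gives the methyl ketone only on work-up, so over-addition is avoided and the α-stereocentre (future C2) is not touched.

Step 2
Reactants: 4 geranyl bromide, 5 methyltriphenylphosphonium bromide
Product: 7 [(3E)-4,8-dimethylnona-3,7-dien-1-yl]triphenylphosphonium bromide, via methylenetriphenylphosphorane 6 (not isolated)
Conditions: 5, n-BuLi, THF, 0 °C; then 4, −78 °C → rt; salt crystallised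
Reagents that add atoms: none
Why: C-alkylation of a phosphorus ylide by a primary allylic bromide (SN2 at the CH2Br carbon, the trisubstituted γ-carbon being too hindered for SN2′), which adds C4 to the geranyl unit and carries the (E)-C6=C7 geometry through unchanged.

Step 3
Reactants: 7 [(3E)-4,8-dimethylnona-3,7-dien-1-yl]triphenylphosphonium bromide, 3 (S)-1-(2,2-dimethyl-1,3-dioxolan-4-yl)ethan-1-one
Product: 9 (4R)-4-[(2Z,5E)-6,10-dimethylundeca-2,5,9-trien-2-yl]-2,2-dimethyl-1,3-dioxolane, via homogeranylidene ylide 8 (not isolated)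
Conditions: 7, KN(SiMe3)2, THF, −78 °C; then 3, −78 → 0 °C
Reagents that add atoms: none
Why: Wittig reaction of a non-stabilised ylide with an α-alkoxy ketone under salt-free kinetic conditions, a combination known to place the ylide chain cis to the oxygen-bearing carbon and so to give the (3Z) alkene; addition at −78 °C should outrun enolisation, so C2 keeps its configuration (its descriptor becomes R only through the priority rules).

Step 4
Reactants: 9 (4R)-4-[(2Z,5E)-6,10-dimethylundeca-2,5,9-trien-2-yl]-2,2-dimethyl-1,3-dioxolane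
Product: 10 (2R,3Z,6E)-3,7,11-trimethyldodeca-3,6,10-triene-1,2-diol
Conditions: AcOH/H2O (4:1), 40 °C
Reagents that add atoms: none
Why: Acid-catalysed acetal hydrolysis under conditions mild enough to leave the allylic C2–O bond and the three alkenes untouched, so C2 and both alkene geometries are kept.

Step 5
Reactants: 10 (2R,3Z,6E)-3,7,11-trimethyldodeca-3,6,10-triene-1,2-diol
Product: 11 (2R,3Z,6E)-2-hydroxy-3,7,11-trimethyldodeca-3,6,10-trien-1-yl 4-methylbenzenesulfonate
Conditions: TsCl, Et3N, Bu2SnO (2 mol%), CH2Cl2, 0 °C → rt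
Reagents that add atoms: TsCl, Cc1ccc(cc1)S(Cl)(=O)=O
Why: Tin-catalysed regioselective sulfonylation of a 1,2-diol, in which the catalyst directs the tosyl group to the primary oxygen only and no stereocentre is touched.

Step 6
Reactants: 11 (2R,3Z,6E)-2-hydroxy-3,7,11-trimethyldodeca-3,6,10-trien-1-yl 4-methylbenzenesulfonate
Product: 12 (2R,3Z,6E)-1-bromo-3,7,11-trimethyldodeca-3,6,10-trien-2-ol
Conditions: LiBr, acetone, 50 °C
Reagents that add atoms: LiBr, [Li+].[Br-]
Why: Finkelstein-type SN2 displacement of the primary tosylate by bromide under neutral conditions, which neither closes an epoxide nor ionises the allylic alcohol, so C2 is unchanged.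

Step 7
Reactants: 12 (2R,3Z,6E)-1-bromo-3,7,11-trimethyldodeca-3,6,10-trien-2-ol
Product: 15 (2R,5aS,7S,9aS)-7-bromo-2-(bromomethyl)-3,6,6,9a-tetramethyl-2,5,5a,6,7,8,9,9a-octahydro-1-benzoxepine, via C10–C11 bromonium ion 13 (not isolated), via C7 carbocation 14 (not isolated)
Conditions: DBDMH (0.55 equiv), chiral BINOL-derived thiophosphoramide (10 mol%), toluene/CH2Cl2, −78 °C
Reagents that add atoms: DBDMH (1,3-dibromo-5,5-dimethylhydantoin), CC1(C)N(Br)C(=O)N(Br)C1=O
Why: The chiral Lewis base passes Br+ from DBDMH to the terminal C10=C11 alkene to give bromonium ion 13, the (E)-C6=C7 alkene opens it at C11 through a chair transition state (6-endo cation–olefin closure of the cyclohexane) to give the tertiary C7 cation 14, and the C2 hydroxyl then captures C7 (seven-membered closure of the oxepane, O–C7 bond), so that C11 and oxygen add anti across C6=C7. The closest known reaction types are the biomimetic bromonium-initiated polyene cyclization that a pendant hydroxyl terminates as a trans-fused bromo-oxepane and the thiophosphoramide-catalysed enantioselective bromocyclization of polyenes with DBDMH. C10 is set by the catalyst, which has to deliver bromine to the Si face of C10 (the C2 carbinol is eight bonds away and should not override it), C6 and C7 follow from C10 because bromine and the C5 chain lie equatorial in the chair and the (E) geometry puts the C7 methyl axial and the incoming oxygen equatorial (trans ring fusion), and C2 is not touched. The step needs site selectivity for C10=C11, which the substrate secures because this is the least hindered trisubstituted alkene while C3=C4 is deactivated by the allylic oxygen and the bromine on C1. It also needs the cation to be trapped by oxygen and not by carbon or by proton loss, which the (3Z) alkene secures by holding the C2 hydroxyl cis to C5 and within reach of C7 while it cannot itself add to C7 (only a four-membered ring, or a five-membered ring through a secondary cation, would result), no second hydroxyl being present. The C10-epimeric series, if formed, is a diastereomer of 15 and should be separable.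

Step 8
Reactants: 15 (2R,5aS,7S,9aS)-7-bromo-2-(bromomethyl)-3,6,6,9a-tetramethyl-2,5,5a,6,7,8,9,9a-octahydro-1-benzoxepine
Product: 16 (2R,3R,4R,5aS,7S,9aS)-7-bromo-2-(bromomethyl)-3,4-epoxy-3,6,6,9a-tetramethyldecahydro-1-benzoxepine
Conditions: DMDO, acetone/CH2Cl2, 0 °C
Reagents that add atoms: dimethyldioxirane (DMDO), CC1(C)OO1
Why: Dioxirane epoxidation of the only alkene under neutral conditions, in which the oxidant should approach the α face, opposite to the bromomethyl group on the neighbouring C2 and to the axial methyl groups on C7 and C11, which sets C3 and C4 (both R) with oxygen on the face required for the C4 hydroxyl.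

Step 9
Reactants: 16 (2R,3R,4R,5aS,7S,9aS)-7-bromo-2-(bromomethyl)-3,4-epoxy-3,6,6,9a-tetramethyldecahydro-1-benzoxepine
Product: 17 (2R,4R,5aS,7S,9aS)-7-bromo-2-(bromomethyl)-6,6,9a-trimethyl-3-methylidenedecahydro-1-benzoxepin-4-ol
Conditions: Et2AlCl, lithium 2,2,6,6-tetramethylpiperidide (gives Et2Al(TMP)), toluene, 0 °C; aq. potassium sodium tartrate
Reagents that add atoms: none
Why: Aluminium-amide-mediated isomerisation of a trisubstituted epoxide to an allylic alcohol, in which aluminium binds the epoxide oxygen and the amide removes, in a syn elimination, a proton from the C3 methyl group (the substituent cis to the C4 hydrogen), so that the C3–O bond breaks, the C3=C15 methylidene forms and the C4–O bond keeps its α configuration (4R).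

**Compound list**

1 | methyl (S)-2,2-dimethyl-1,3-dioxolane-4-carboxylate | COC(=O)[C@@H]1COC(C)(C)O1 | starting material
2 | (S)-N-methoxy-N,2,2-trimethyl-1,3-dioxolane-4-carboxamide (Weinreb amide) | CON(C)C(=O)[C@@H]1COC(C)(C)O1 | intermediate
3 | (S)-1-(2,2-dimethyl-1,3-dioxolan-4-yl)ethan-1-one | CC(=O)[C@@H]1COC(C)(C)O1 | intermediate
4 | geranyl bromide, (2E)-1-bromo-3,7-dimethylocta-2,6-diene | BrC/C=C(\C)CCC=C(C)C | starting material
5 | methyltriphenylphosphonium bromide | C[P+](c1ccccc1)(c1ccccc1)c1ccccc1.[Br-] | starting material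
6 | methylenetriphenylphosphorane | C=P(c1ccccc1)(c1ccccc1)c1ccccc1 | intermediate
7 | [(3E)-4,8-dimethylnona-3,7-dien-1-yl]triphenylphosphonium bromide | CC(C)=CCC/C(C)=C/CC[P+](c1ccccc1)(c1ccccc1)c1ccccc1.[Br-] | intermediate
8 | [(3E)-4,8-dimethylnona-3,7-dien-1-ylidene]triphenylphosphorane (homogeranylidene ylide) | CC(C)=CCC/C(C)=C/CC=P(c1ccccc1)(c1ccccc1)c1ccccc1 | intermediate
9 | (4R)-4-[(2Z,5E)-6,10-dimethylundeca-2,5,9-trien-2-yl]-2,2-dimethyl-1,3-dioxolane | C/C(=C/C/C=C(\C)CCC=C(C)C)[C@@H]1COC(C)(C)O1 | intermediate
10 | (2R,3Z,6E)-3,7,11-trimethyldodeca-3,6,10-triene-1,2-diol | C/C(=C/C/C=C(\C)CCC=C(C)C)[C@@H](O)CO | intermediate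
11 | (2R,3Z,6E)-2-hydroxy-3,7,11-trimethyldodeca-3,6,10-trien-1-yl 4-methylbenzenesulfonate | C/C(=C/C/C=C(\C)CCC=C(C)C)[C@@H](O)COS(=O)(=O)c1ccc(C)cc1 | intermediate
12 | (2R,3Z,6E)-1-bromo-3,7,11-trimethyldodeca-3,6,10-trien-2-ol | C/C(=C/C/C=C(\C)CCC=C(C)C)[C@@H](O)CBr | intermediate
13 | C10–C11 bromonium ion of 12 (10S, bromine on the Si face of C10) | C/C(=C/C/C=C(\C)CC[C@@H]1[Br+]C1(C)C)[C@@H](O)CBr | intermediate
14 | monocyclic C7 carbocation, 4-bromo-2-[(2Z,4R)-5-bromo-4-hydroxy-3-methylpent-2-en-1-yl]-1,3,3-trimethylcyclohexan-1-ylium (bromine and side chain equatorial) | C/C(=C/C[C@@H]1[C+](C)CC[C@H](Br)C1(C)C)[C@@H](O)CBr | intermediate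
15 | (2R,5aS,7S,9aS)-7-bromo-2-(bromomethyl)-3,6,6,9a-tetramethyl-2,5,5a,6,7,8,9,9a-octahydro-1-benzoxepine | CC1=CC[C@H]2C(C)(C)[C@@H](Br)CC[C@]2(C)O[C@H]1CBr | intermediate
16 | (2R,3R,4R,5aS,7S,9aS)-7-bromo-2-(bromomethyl)-3,4-epoxy-3,6,6,9a-tetramethyldecahydro-1-benzoxepine (α-epoxide) | C[C@@]12O[C@@H]1C[C@H]3C(C)(C)[C@@H](Br)CC[C@]3(C)O[C@H]2CBr | intermediate
17 | (2R,4R,5aS,7S,9aS)-7-bromo-2-(bromomethyl)-6,6,9a-trimethyl-3-methylidenedecahydro-1-benzoxepin-4-ol | C=C1[C@H](O)C[C@H]2C(C)(C)[C@@H](Br)CC[C@]2(C)O[C@H]1CBr | target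

**Step count and risks**

Total step count: 9. Longest linear sequence: 8 steps (steps 1 and 3–9 from 1; equally steps 2–9 from 4).

Steps most likely to fail:

1. Step 7. What may go wrong: proton loss from cation 14 outruns ring closure by the C2 hydroxyl, or the catalyst selects the C10 face incompletely. Fallback, from 12 back to 15: the same catalysed bromination is accepted at the monocyclic stage, where proton loss from 14 gives the diene alcohol (2R,3Z)-1-bromo-5-[(1R,3S)-3-bromo-2,2-dimethyl-6-methylidenecyclohexyl]-3-methylpent-3-en-2-ol F1. The C10-epimeric diastereomer is removed by chromatography at this stage. A separate Brønsted-acid hydroalkoxylation (TfOH, 5 mol%, CH2Cl2, −40 °C) then protonates the exocyclic alkene, regenerates 14 under conditions where proton loss is reversible, and closes the O–C7 bond to give 15.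

2. Step 9. What may go wrong: the amide base removes a proton next to the C1 bromide (loss of HBr) or from C5 instead of from the C3 methyl group. Fallback, from 16 back to 17: electrophilic opening replaces the basic reagent. TMSOTf/2,6-lutidine in toluene at −78 °C opens the epoxide at tertiary C3 and DBU removes a methyl proton, which should give the silyl ether (2R,4R,5aS,7S,9aS)-7-bromo-2-(bromomethyl)-6,6,9a-trimethyl-3-methylidene-4-[(trimethylsilyl)oxy]decahydro-1-benzoxepine F2. K2CO3 in MeOH then frees the alcohol 17.

3. Step 8. What may go wrong: the oxidant attacks the β face (reversed facial selectivity). Fallback, from 15 back to 16: a halohydrin sequence that inverts the facial outcome. NBS in THF/H2O puts bromine on the face the oxidant prefers and water on C3 from the other face, giving the bromohydrin (2R,3S,4S,5aS,7S,9aS)-4,7-dibromo-2-(bromomethyl)-3,6,6,9a-tetramethyldecahydro-1-benzoxepin-3-ol F3. K2CO3 in MeOH then closes the epoxide by backside displacement of the C4 bromide, which gives 16.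

**Further compounds**

F1 | step 7 | (2R,3Z)-1-bromo-5-[(1R,3S)-3-bromo-2,2-dimethyl-6-methylidenecyclohexyl]-3-methylpent-3-en-2-ol | C/C(=C/C[C@@H]1C(=C)CC[C@H](Br)C1(C)C)[C@@H](O)CBr
F2 | step 9 | (2R,4R,5aS,7S,9aS)-7-bromo-2-(bromomethyl)-6,6,9a-trimethyl-3-methylidene-4-[(trimethylsilyl)oxy]decahydro-1-benzoxepine | C=C1[C@H](O[Si](C)(C)C)C[C@H]2C(C)(C)[C@@H](Br)CC[C@]2(C)O[C@H]1CBr
F3 | step 8 | (2R,3S,4S,5aS,7S,9aS)-4,7-dibromo-2-(bromomethyl)-3,6,6,9a-tetramethyldecahydro-1-benzoxepin-3-ol | C[C@@]1(O)[C@@H](Br)C[C@H]2C(C)(C)[C@@H](Br)CC[C@]2(C)O[C@H]1CBr
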